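The fourteen ring carbons are labelled C1–C14: C1 bears the CMe2 carbon C15, C3 is the O-bearing CH, C4 and C8 are the CH–CO2H carbons, and C11=C12 is the alkene. The route rests on cutting the oxolane ring (O, C3, C2, C1, C15) at O–C15. C15 is tertiary and not a stereocentre, so it can be ionised and trapped by the C3 hydroxyl while C1, C3 and C4 stay untouched. The precursor is the complete 14-membered carbocycle with a free C3–OH and a silylated C15 carbinol. It is built from a twofold-symmetric pimeloyl bis-imide, a (Z)-vinyl iodide and an epoxide-derived C1 unit, and closed by B-alkyl Suzuki macrocyclisation. One acid treatment then desilylates and closes the oxolane.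

Key step: step 11

Remark: 3-[(tert-butyldimethylsilyl)oxy]propanal, 4-methylpent-3-en-1-ol and the L-fructose-derived Shi ketone are taken as purchasable; the L-ketone is assumed to give the (S)-epoxide in step 5, the mirror image of the sense known for the D-ketone.

Step 1
Reactants: 1 (S)-4-benzyl-1,3-oxazolidin-2-one; 2 heptanedioyl dichloride
Product: 4 1,7-bis[(4S)-4-benzyl-2-oxo-1,3-oxazolidin-3-yl]heptane-1,7-dione, via lithiated oxazolidinone 3 (not isolated)
Conditions: 1 (2.05 equiv), n-BuLi (2.0 equiv), THF, −78 °C; then 2 (1.0 equiv), −78 → 0 °C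
Reagents that add atoms: second equivalent of 1 (S)-4-benzyl-1,3-oxazolidin-2-one, O=C1N[C@@H](Cc2ccccc2)CO1
Why: In this twofold N-acylation each acid chloride terminus of 2 takes up one lithiated oxazolidinone, so two equivalents of 1 are built into the symmetric bis-imide, and no new stereocentre arises.

Step 2
Reactants: 5 3-[(tert-butyldimethylsilyl)oxy]propanal; 6 ethyltriphenylphosphonium iodide
Product: 10 tert-butyl{[(3Z)-4-iodopent-3-en-1-yl]oxy}dimethylsilane, via ethylidene ylide 7 (not isolated), via iodoethylphosphonium iodide 8 (not isolated), via iodoethylidene ylide 9 (not isolated)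
Conditions: 6, n-BuLi, THF, rt; I2, −78 °C; NaN(SiMe3)2, −20 °C; then 5, −78 → −20 °C
Reagents that add atoms: iodine, [I][I]
Why: In this Stork–Zhao olefination the α-iodo ylide should add to the unhindered aldehyde through the kinetically preferred cis-oxaphosphetane, placing iodine cis to the chain in the (Z)-2-iodoalk-2-ene.

Step 3
Reactants: 10 tert-butyl{[(3Z)-4-iodopent-3-en-1-yl]oxy}dimethylsilane
Product: 11 (3Z)-4-iodopent-3-en-1-ol
Conditions: camphorsulfonic acid (10 mol%), MeOH, 0 °C → rt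
Reagents that add atoms: none
Why: Acid-catalysed methanolysis should remove the primary silyl ether and leave the vinyl iodide untouched.

Step 4
Reactants: 11 (3Z)-4-iodopent-3-en-1-ol; 4 1,7-bis[(4S)-4-benzyl-2-oxo-1,3-oxazolidin-3-yl]heptane-1,7-dione
Product: 14 (2R)-1,7-bis[(4S)-4-benzyl-2-oxo-1,3-oxazolidin-3-yl]-2-[(3Z)-4-iodopent-3-en-1-yl]heptane-1,7-dione, via triflate 12 (not isolated), via disodium bis-enolate 13 (not isolated)
Conditions: (a) 11, Tf2O, 2,6-lutidine, CH2Cl2, −78 °C; (b) 4 (1.5 equiv), NaN(SiMe3)2 (3.1 equiv), THF, −78 °C; then 12 (1.0 equiv), −78 °C; AcOH quench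
Reagents that add atoms: none
Why: In this Evans alkylation the chelated sodium (Z)-enolate should be attacked by the primary triflate on the face opposite the benzyl group to set C8 as R, while full bis-enolate formation removes the electrophilic imide that could trigger Dieckmann closure and the limiting triflate restrains double alkylation.

Step 5
Reactants: 15 4-methylpent-3-en-1-ol
Product: 16 2-[(2S)-3,3-dimethyloxiran-2-yl]ethan-1-ol
Conditions: L-fructose-derived Shi ketone (30 mol%), Oxone (2KHSO5·KHSO4·K2SO4), K2CO3, Bu4NHSO4, MeCN/dimethoxymethane/aqueous buffer (pH 10.5), 0 °C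
Reagents that add atoms: potassium peroxymonosulfate, [K+].[O-]S(=O)(=O)OO
Why: In this Shi epoxidation the chiral dioxirane should transfer oxygen to one face of the trisubstituted alkene through a spiro transition state, and the L-fructose-derived ketone is chosen because it should deliver the (S)-epoxide.

Step 6
Reactants: 16 2-[(2S)-3,3-dimethyloxiran-2-yl]ethan-1-ol
Product: 17 (3S)-3-ethenyl-4-methylpentane-1,4-diol
Conditions: CH2=CHMgBr (3.5 equiv), CuI (15 mol%), THF, −30 → 0 °C
Reagents that add atoms: vinylmagnesium bromide, C=C[Mg]Br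
Why: Copper-catalysed SN2 opening of the epoxide by the vinyl Grignard reagent should occur at the less substituted carbon C1 with inversion, which fixes C1 and releases the tertiary C15 alcohol.

Step 7
Reactants: 17 (3S)-3-ethenyl-4-methylpentane-1,4-diol
Product: 18 (3S)-3-ethenyl-4-methyl-1,4-bis[(triethylsilyl)oxy]pentane
Conditions: Et3SiOTf (2.4 equiv), 2,6-lutidine, CH2Cl2, −78 → 0 °C
Reagents that add atoms: triethylsilyl trifluoromethanesulfonate, CC[Si](CC)(CC)OS(=O)(=O)C(F)(F)F
Why: In this twofold O-silylation the silyl triflate is reactive enough to silylate the tertiary as well as the primary hydroxyl (two equivalents are taken up), which prevents lactol formation once C3 becomes an aldehyde.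

Step 8
Reactants: 18 (3S)-3-ethenyl-4-methyl-1,4-bis[(triethylsilyl)oxy]pentane
Product: 19 (3S)-3-ethenyl-4-methyl-4-[(triethylsilyl)oxy]pentanal
Conditions: (COCl)2, DMSO, CH2Cl2, −78 → −35 °C; Et3N, −78 °C → rt
Reagents that add atoms: none
Why: Under Swern conditions a primary triethylsilyl ether should be cleaved and oxidised directly to the aldehyde, while the hindered tertiary silyl ether is not attacked.

Step 9
Reactants: 14 (2R)-1,7-bis[(4S)-4-benzyl-2-oxo-1,3-oxazolidin-3-yl]-2-[(3Z)-4-iodopent-3-en-1-yl]heptane-1,7-dione; 19 (3S)-3-ethenyl-4-methyl-4-[(triethylsilyl)oxy]pentanal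
Product: 22 (2R,6S)-1,7-bis[(4S)-4-benzyl-2-oxo-1,3-oxazolidin-3-yl]-6-[(1R,3S)-3-ethenyl-1-hydroxy-4-methyl-4-(triethylsilyloxy)pentyl]-2-[(3Z)-4-iodopent-3-en-1-yl]heptane-1,7-dione, via boron enolate 20 (not isolated), via boron aldolate 21 (not isolated)
Conditions: Bu2BOTf, i-Pr2NEt, CH2Cl2, 0 °C; 19, −78 → 0 °C; then pH 7 buffer, MeOH, 30% H2O2, 0 °C
Reagents that add atoms: none
Why: In this Evans syn-aldol only the α-unbranched imide should be enolised to the (Z)-boron enolate, which adds to 19 through a Zimmerman–Traxler chair on the face opposite the benzyl group and so sets C3 as R and C4 as S.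

Step 10
Reactants: 22 (2R,6S)-1,7-bis[(4S)-4-benzyl-2-oxo-1,3-oxazolidin-3-yl]-6-[(1R,3S)-3-ethenyl-1-hydroxy-4-methyl-4-(triethylsilyloxy)pentyl]-2-[(3Z)-4-iodopent-3-en-1-yl]heptane-1,7-dione
Product: 24 (1R,3R,4S,8R,11Z)-3-hydroxy-12-methyl-1-[2-(triethylsilyloxy)propan-2-yl]cyclotetradec-11-ene-4,8-dicarbonyl bis[(4S)-4-benzyl-1,3-oxazolidin-2-one] (ring locants are the labels C1–C14), via B-alkyl borane 23 (not isolated)
Conditions: 9-BBN (2.5 equiv), THF, rt; then slow addition to PdCl2(dppf) (15 mol%), AsPh3, Cs2CO3, DMF/THF/H2O, rt, 2 mM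
Reagents that add atoms: none
Why: In this B-alkyl Suzuki–Miyaura macrocyclisation, selective hydroboration of the monosubstituted vinyl group (the excess borane covers reversible O-borylation of the C3 alcohol) and intramolecular sp3–sp2 coupling with retention at the vinyl iodide should form the C12–C13 bond, the 14-membered ring and the (Z)-trisubstituted alkene in one operation.

Step 11
Reactants: 24 (1R,3R,4S,8R,11Z)-3-hydroxy-12-methyl-1-[2-(triethylsilyloxy)propan-2-yl]cyclotetradec-11-ene-4,8-dicarbonyl bis[(4S)-4-benzyl-1,3-oxazolidin-2-one]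
Product: 26 (1R,4Z,8R,12S,13R)-4,15,15-trimethyl-14-oxabicyclo[11.2.1]hexadec-4-ene-8,12-dicarbonyl bis[(4S)-4-benzyl-1,3-oxazolidin-2-one], via diol 25 (not isolated)
Conditions: TsOH·H2O (0.3 equiv), MeOH/CH2Cl2, rt; then solvent exchange to MeNO2, rt
Reagents that add atoms: none
Why: The sulfonic acid in methanol should first cleave the tertiary silyl ether to diol 25; in nitromethane the same acid protonates the tertiary C15 hydroxyl, water leaves, and the C15 cation (or its tight ion pair) is captured by the C3 hydroxyl in an SN1 cycloetherification. The closest known reaction type is the acid-catalysed cyclodehydration of 1,4-diols with one tertiary carbinol terminus to 2,2-dialkyl oxolanes. The oxolane (O, C3, C2, C1, C15) closes in the 5-exo mode at C15, the departing water lying outside the new ring. No stereocentre is created: C15 carries two methyl groups, and C1, C3 and C4 keep the configurations set in steps 6 and 9 because only the C15–O bond is broken, so the cis bridge across the oxolane follows from 1R,3R. The step needs capture by oxygen to outrun E1 loss and attack of the C11=C12 alkene on the cation; the 1,4-relationship of C3–OH and C15 (five-membered transition state) secures this, and any isopropenyl by-product should be re-protonated and funnelled to the ether.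

Step 12
Reactants: 26 (1R,4Z,8R,12S,13R)-4,15,15-trimethyl-14-oxabicyclo[11.2.1]hexadec-4-ene-8,12-dicarbonyl bis[(4S)-4-benzyl-1,3-oxazolidin-2-one]
Product: 28 (1R,4Z,8R,12S,13R)-4,15,15-trimethyl-14-oxabicyclo[11.2.1]hexadec-4-ene-8,12-dicarboxylic acid, via bis-peroxy acid 27 (not isolated)
Conditions: LiOH·H2O, 30% H2O2, THF/H2O, 0 °C; Na2SO3; then 1 M HCl
Reagents that add atoms: hydrogen peroxide, OO
Why: Lithium hydroperoxide should attack the exocyclic imide carbonyls selectively even at these α-branched acyl groups, and sulfite reduction of the peracids should give the diacid without epimerisation at C4 or C8.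

Compound list
1 | (S)-4-benzyl-1,3-oxazolidin-2-one | O=C1N[C@@H](Cc2ccccc2)CO1 | starting material
2 | heptanedioyl dichloride (pimeloyl chloride) | O=C(Cl)CCCCCC(Cl)=O | starting material
3 | 3-lithio-(S)-4-benzyl-1,3-oxazolidin-2-one | [Li]N1[C@@H](Cc2ccccc2)COC1=O | intermediate
4 | 1,7-bis[(4S)-4-benzyl-2-oxo-1,3-oxazolidin-3-yl]heptane-1,7-dione | O=C(CCCCCC(=O)N1[C@@H](Cc2ccccc2)COC1=O)N1[C@@H](Cc2ccccc2)COC1=O | intermediate
5 | 3-[(tert-butyldimethylsilyl)oxy]propanal | O=CCCO[Si](C)(C)C(C)(C)C | starting material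
6 | ethyltriphenylphosphonium iodide | CC[P+](c1ccccc1)(c1ccccc1)c1ccccc1.[I-] | starting material
7 | ethylidenetriphenylphosphorane | CC=P(c1ccccc1)(c1ccccc1)c1ccccc1 | intermediate
8 | (1-iodoethyl)triphenylphosphonium iodide | CC(I)[P+](c1ccccc1)(c1ccccc1)c1ccccc1.[I-] | intermediate
9 | (1-iodoethylidene)triphenylphosphorane | CC(I)=P(c1ccccc1)(c1ccccc1)c1ccccc1 | intermediate
10 | tert-butyl{[(3Z)-4-iodopent-3-en-1-yl]oxy}dimethylsilane | C/C(I)=C/CCO[Si](C)(C)C(C)(C)C | intermediate
11 | (3Z)-4-iodopent-3-en-1-ol | C/C(I)=C/CCO | intermediate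
12 | (3Z)-4-iodopent-3-en-1-yl trifluoromethanesulfonate | C/C(I)=C/CCOS(=O)(=O)C(F)(F)F | intermediate
13 | disodium bis[(Z)-enolate] of 4 | [Na+].[Na+].[O-]/C(N1[C@@H](Cc2ccccc2)COC1=O)=C\CCC/C=C(\[O-])N1[C@@H](Cc2ccccc2)COC1=O | intermediate
14 | (2R)-1,7-bis[(4S)-4-benzyl-2-oxo-1,3-oxazolidin-3-yl]-2-[(3Z)-4-iodopent-3-en-1-yl]heptane-1,7-dione | C/C(I)=C/CC[C@H](C(=O)N1[C@@H](Cc2ccccc2)COC1=O)CCCCC(=O)N1[C@@H](Cc2ccccc2)COC1=O | intermediate
15 | 4-methylpent-3-en-1-ol | CC(C)=CCCO | starting material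
16 | 2-[(2S)-3,3-dimethyloxiran-2-yl]ethan-1-ol | OCC[C@@H]1OC1(C)C | intermediate
17 | (3S)-3-ethenyl-4-methylpentane-1,4-diol | OCC[C@@H](C=C)C(C)(C)O | intermediate
18 | (3S)-3-ethenyl-4-methyl-1,4-bis[(triethylsilyl)oxy]pentane | CC[Si](CC)(CC)OCC[C@@H](C=C)C(C)(C)O[Si](CC)(CC)CC | intermediate
19 | (3S)-3-ethenyl-4-methyl-4-[(triethylsilyl)oxy]pentanal | O=CC[C@@H](C=C)C(C)(C)O[Si](CC)(CC)CC | intermediate
20 | dibutylboron (Z)-enolate of 14 at the unbranched acyl arm | C/C(I)=C/CC[C@H](C(=O)N1[C@@H](Cc2ccccc2)COC1=O)CCC/C=C(\OB(CCCC)CCCC)N1[C@@H](Cc2ccccc2)COC1=O | intermediate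
21 | O-dibutylboryl aldolate of 22 | C/C(I)=C/CC[C@H](C(=O)N1[C@@H](Cc2ccccc2)COC1=O)CCC[C@H](C(=O)N1[C@@H](Cc2ccccc2)COC1=O)[C@H](OB(CCCC)CCCC)C[C@@H](C=C)C(C)(C)O[Si](CC)(CC)CC | intermediate
22 | (2R,6S)-1,7-bis[(4S)-4-benzyl-2-oxo-1,3-oxazolidin-3-yl]-6-[(1R,3S)-3-ethenyl-1-hydroxy-4-methyl-4-(triethylsilyloxy)pentyl]-2-[(3Z)-4-iodopent-3-en-1-yl]heptane-1,7-dione | C/C(I)=C/CC[C@H](C(=O)N1[C@@H](Cc2ccccc2)COC1=O)CCC[C@H](C(=O)N1[C@@H](Cc2ccccc2)COC1=O)[C@H](O)C[C@@H](C=C)C(C)(C)O[Si](CC)(CC)CC | intermediate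
23 | B-alkyl-9-borabicyclo[3.3.1]nonane adduct of 22 (boron on C13) | C/C(I)=C/CC[C@H](C(=O)N1[C@@H](Cc2ccccc2)COC1=O)CCC[C@H](C(=O)N1[C@@H](Cc2ccccc2)COC1=O)[C@H](O)C[C@@H](CCB1C2CCCC1CCC2)C(C)(C)O[Si](CC)(CC)CC | intermediate
24 | (1R,3R,4S,8R,11Z)-3-hydroxy-12-methyl-1-[2-(triethylsilyloxy)propan-2-yl]cyclotetradec-11-ene-4,8-dicarbonyl bis[(4S)-4-benzyl-1,3-oxazolidin-2-one] | C/C1=C/CC[C@H](C(=O)N2[C@@H](Cc3ccccc3)COC2=O)CCC[C@H](C(=O)N2[C@@H](Cc3ccccc3)COC2=O)[C@H](O)C[C@@H](CC1)C(C)(C)O[Si](CC)(CC)CC | intermediate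
25 | (1R,3R,4S,8R,11Z)-3-hydroxy-1-(2-hydroxypropan-2-yl)-12-methylcyclotetradec-11-ene-4,8-dicarbonyl bis[(4S)-4-benzyl-1,3-oxazolidin-2-one] | C/C1=C/CC[C@H](C(=O)N2[C@@H](Cc3ccccc3)COC2=O)CCC[C@H](C(=O)N2[C@@H](Cc3ccccc3)COC2=O)[C@H](O)C[C@@H](CC1)C(C)(C)O | intermediate
26 | (1R,4Z,8R,12S,13R)-4,15,15-trimethyl-14-oxabicyclo[11.2.1]hexadec-4-ene-8,12-dicarbonyl bis[(4S)-4-benzyl-1,3-oxazolidin-2-one] | C/C1=C/CC[C@H](C(=O)N2[C@@H](Cc3ccccc3)COC2=O)CCC[C@H](C(=O)N2[C@@H](Cc3ccccc3)COC2=O)[C@H]2C[C@@H](CC1)C(C)(C)O2 | intermediate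
27 | (1R,4Z,8R,12S,13R)-4,15,15-trimethyl-14-oxabicyclo[11.2.1]hexadec-4-ene-8,12-dicarboperoxoic acid | C/C1=C/CC[C@H](C(=O)OO)CCC[C@H](C(=O)OO)[C@H]2C[C@@H](CC1)C(C)(C)O2 | intermediate
28 | (1R,4Z,8R,12S,13R)-4,15,15-trimethyl-14-oxabicyclo[11.2.1]hexadec-4-ene-8,12-dicarboxylic acid | C/C1=C/CC[C@H](C(=O)O)CCC[C@H](C(=O)O)[C@H]2C[C@@H](CC1)C(C)(C)O2 | target

Total steps: 12. Longest linear sequence: 8 steps (steps 5, 6, 7, 8, 9, 10, 11, 12).

Steps most likely to fail

Step 10. The aqueous carbonate of the coupling may hydrolyse the imides or cleave the aldol by retro-aldol reaction, and intermolecular coupling may give oligomers. The fallback takes the base-labile auxiliaries off before the ring closure. It sets out from 22: MeOMgBr in MeOH at 0 °C should exchange both imides for methyl esters to give the seco hydroxy diester F1. 9-BBN should convert its vinyl group into the B-alkyl borane F2, which is cyclised under the same palladium conditions to the macrocyclic hydroxy diester F3. TsOH·H2O in MeOH and then MeNO2 should remove the silyl group (diol diester F4) and close the oxolane to the diester F5. LiOH in THF/MeOH/H2O should then saponify F5, and the fallback comes back to the route at 28.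

Step 4. C-alkylation by the unactivated triflate may be slow, so that enolate decomposition, double alkylation or Dieckmann-type self-condensation overtake it. The fallback uses an activated electrophile and builds the vinyl iodide afterwards. It sets out from 4: the bis-enolate 13 is alkylated with allyl iodide to the mono-allyl bis-imide F6. 9-BBN should give the borane F7, buffered H2O2 (NaOAc) the primary alcohol F8, and Dess–Martin periodinane the aldehyde F9. Stork–Zhao olefination of F9 with ylide 9 should then give 14, where the fallback comes back to the route.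

Step 6. Attack of the vinyl copper reagent at the hindered secondary carbon may be slow, so that Lewis-acid-induced rearrangement of the epoxide or internal attack by the magnesium alkoxide takes over. The fallback uses a small linear nucleophile and adjusts the oxidation level afterwards. It sets out from 16: LiC≡CH·H2NCH2CH2NH2 in DMSO should open the epoxide at C1 with inversion to the alkynyl diol F10. Semihydrogenation over Pd/CaCO3 poisoned with Pb(OAc)2, with quinoline, should then give 17, where the fallback comes back to the route.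

Further compounds
F1 | step 10 | dimethyl (2S,6R)-2-[(1R,3S)-3-ethenyl-1-hydroxy-4-methyl-4-(triethylsilyloxy)pentyl]-6-[(3Z)-4-iodopent-3-en-1-yl]heptanedioate | C/C(I)=C/CC[C@H](C(=O)OC)CCC[C@H](C(=O)OC)[C@H](O)C[C@@H](C=C)C(C)(C)O[Si](CC)(CC)CC
F2 | step 10 | B-alkyl-9-borabicyclo[3.3.1]nonane adduct of F1 (boron on C13) | C/C(I)=C/CC[C@H](C(=O)OC)CCC[C@H](C(=O)OC)[C@H](O)C[C@@H](CCB1C2CCCC1CCC2)C(C)(C)O[Si](CC)(CC)CC
F3 | step 10 | dimethyl (1R,3R,4S,8R,11Z)-3-hydroxy-12-methyl-1-[2-(triethylsilyloxy)propan-2-yl]cyclotetradec-11-ene-4,8-dicarboxylate | C/C1=C/CC[C@H](C(=O)OC)CCC[C@H](C(=O)OC)[C@H](O)C[C@@H](CC1)C(C)(C)O[Si](CC)(CC)CC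
F4 | step 10 | dimethyl (1R,3R,4S,8R,11Z)-3-hydroxy-1-(2-hydroxypropan-2-yl)-12-methylcyclotetradec-11-ene-4,8-dicarboxylate | C/C1=C/CC[C@H](C(=O)OC)CCC[C@H](C(=O)OC)[C@H](O)C[C@@H](CC1)C(C)(C)O
F5 | step 10 | dimethyl (1R,4Z,8R,12S,13R)-4,15,15-trimethyl-14-oxabicyclo[11.2.1]hexadec-4-ene-8,12-dicarboxylate | C/C1=C/CC[C@H](C(=O)OC)CCC[C@H](C(=O)OC)[C@H]2C[C@@H](CC1)C(C)(C)O2
F6 | step 4 | (2R)-1,7-bis[(4S)-4-benzyl-2-oxo-1,3-oxazolidin-3-yl]-2-(prop-2-en-1-yl)heptane-1,7-dione | C=CC[C@H](C(=O)N1[C@@H](Cc2ccccc2)COC1=O)CCCCC(=O)N1[C@@H](Cc2ccccc2)COC1=O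
F7 | step 4 | B-alkyl-9-borabicyclo[3.3.1]nonane adduct of F6 (boron on the terminal carbon) | B1(C2CCCC1CCC2)CCC[C@H](C(=O)N1[C@@H](Cc2ccccc2)COC1=O)CCCCC(=O)N1[C@@H](Cc2ccccc2)COC1=O
F8 | step 4 | (2R)-1,7-bis[(4S)-4-benzyl-2-oxo-1,3-oxazolidin-3-yl]-2-(3-hydroxypropyl)heptane-1,7-dione | OCCC[C@H](C(=O)N1[C@@H](Cc2ccccc2)COC1=O)CCCCC(=O)N1[C@@H](Cc2ccccc2)COC1=O
F9 | step 4 | (4R)-4,8-bis{[(4S)-4-benzyl-2-oxo-1,3-oxazolidin-3-yl]carbonyl}octanal | O=CCC[C@H](C(=O)N1[C@@H](Cc2ccccc2)COC1=O)CCCCC(=O)N1[C@@H](Cc2ccccc2)COC1=O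
F10 | step 6 | (3S)-3-ethynyl-4-methylpentane-1,4-diol | OCC[C@@H](C#C)C(C)(C)O
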